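**Retrosynthetic overview**
1. The quinone is made last: target 25 comes from tetra-MOM isoflavan 23 by acid unmasking and air oxidation of the freed 2',4',5'-triol.
2. The pyran ring of 23 is closed from phenol/primary alcohol 22 (Mitsunobu, O1–C2), and 22 comes from lactone 21 by hydride reduction.
3. Key disconnection C3–C1': 21 comes from racemic 3-chlorolactone 15 and aryl iodide 20; the planar C3 lactone radical is captured by a chiral arylnickel, so both enantiomers of 15 converge to 3R.
4. 15 comes from coumarin 13, built from symmetric phenol 7 and propiolic acid (gold hydroarylation forms the lactone ring first); 5-OMe and 7-OMOM are set on diol 11.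
5. Both arenes come from one intermediate 5 (resorcinol + prenyl bromide): 7 by C–H borylation/oxidation, 20 by ortho-lithiation/hydroxylation, MOM protection and iodination. Ring order: lactone → opened → chroman → quinone.

Abbreviations: MOM = methoxymethyl; prenyl = 3-methylbut-2-en-1-yl.

Assumption: the sense of induction of the bioxazoline ligand in step 11 is fixed by a preliminary screen; the (4S,4'S) ligand is written, and its mirror image is used if it gives 3S.

**Step 1**
Reactants: 1 resorcinol
Product: 2 1,3-bis(methoxymethoxy)benzene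
Conditions: NaH (2.4 equiv), MOMCl (2.4 equiv), DMF, 0 °C to rt
Reagents that add atoms: chloromethyl methyl ether, COCCl
Why: Williamson etherification of both phenoxides (MOM protection) installs the two groups that later direct metalation; no stereocenter.

**Step 2**
Reactants: 2 1,3-bis(methoxymethoxy)benzene; 3 prenyl bromide
Product: 5 1,3-bis(methoxymethoxy)-2-prenylbenzene, via 2-lithio arene 4 (not isolated)
Conditions: n-BuLi (1.1 equiv), THF, 0 °C, 1 h; CuI (10 mol %), then 3, –78 °C to rt
Reagents that add atoms: none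
Why: Directed ortho-metalation removes the C2–H flanked by both MOM ethers, and the aryllithium is alkylated at the primary carbon of the allylic bromide.

**Step 3**
Reactants: 5 1,3-bis(methoxymethoxy)-2-prenylbenzene
Product: 7 3,5-bis(methoxymethoxy)-4-prenylphenol, via pinacol boronate 6 (not isolated)
Conditions: [Ir(OMe)(cod)]2 (1.5 mol %), 4,4'-di-tert-butyl-2,2'-bipyridine (3 mol %), B2pin2 (0.55 equiv), THF, 80 °C; then 30% H2O2, aq. NaOH, 0 °C
Reagents that add atoms: hydrogen peroxide, OO
Why: Sterically governed iridium-catalysed aromatic C–H borylation reaches only C5, the one ring C–H with no ortho substituent, and the C–B bond is then oxidised to the phenol (C–H borylation/oxidation).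

**Step 4**
Reactants: 7 3,5-bis(methoxymethoxy)-4-prenylphenol; 8 propiolic acid
Product: 9 3,5-bis(methoxymethoxy)-4-prenylphenyl prop-2-ynoate
Conditions: DCC (1.2 equiv), DMAP (5 mol %), CH2Cl2, –20 to 0 °C
Reagents that add atoms: none
Why: Steglich carbodiimide esterification of the only free phenol; low temperature suppresses conjugate addition to the ynoate.

**Step 5**
Reactants: 9 3,5-bis(methoxymethoxy)-4-prenylphenyl prop-2-ynoate
Product: 11 5,7-dihydroxy-6-prenyl-2H-chromen-2-one, via bis-MOM coumarin 10 (not isolated)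
Conditions: Ph3PAuCl (3 mol %), AgSbF6 (3 mol %), 1,2-dichloroethane, rt; then MeOH, 2 M HCl, 40 °C
Reagents that add atoms: none
Why: Gold π-activation of the ynoate triggers 6-endo intramolecular hydroarylation at either of the two equivalent ortho carbons, so the coumarin forms with the ring oxygen para to the prenyl group; acetal exchange with methanol then removes both MOM groups.

**Step 6**
Reactants: 11 5,7-dihydroxy-6-prenyl-2H-chromen-2-one
Product: 13 5-methoxy-7-(methoxymethoxy)-6-prenyl-2H-chromen-2-one, via 7-MOM ether 12 (not isolated)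
Conditions: MOMCl (1.05 equiv), K2CO3, acetone, 0 °C; then MeI (3 equiv), 50 °C
Reagents that add atoms: chloromethyl methyl ether, COCCl; iodomethane, CI
Why: Sequential Williamson etherification: the 7-OH (more acidic through para conjugation with the pyranone, and less hindered than the peri 5-OH) takes the single equivalent of MOMCl, and the remaining 5-OH is then methylated.

**Step 7**
Reactants: 13 5-methoxy-7-(methoxymethoxy)-6-prenyl-2H-chromen-2-one
Product: 15 racemic 3-chloro-5-methoxy-7-(methoxymethoxy)-6-prenylchroman-2-one, via lithium enolate 14 (not isolated)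
Conditions: LiBH(s-Bu)3 (1.1 equiv), THF, –78 °C; then NCS (1.2 equiv), –78 to –40 °C; pH 7 buffer
Reagents that add atoms: N-chlorosuccinimide, O=C1CCC(=O)N1Cl
Why: Conjugate reduction of the coumarin by the bulky borohydride gives the lactone enolate, which is chlorinated at carbon (reductive α-halogenation); C3 is formed racemic on purpose.

**Step 8**
Reactants: 5 1,3-bis(methoxymethoxy)-2-prenylbenzene
Product: 18 2,4-bis(methoxymethoxy)-3-prenylphenol, via aryllithium 16 (not isolated), via dimethyl boronate 17 (not isolated)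
Conditions: n-BuLi (1.2 equiv), TMEDA (1.2 equiv), THF, 0 °C; B(OMe)3, –78 °C to rt; then 30% H2O2, aq. NaOH, 0 °C
Reagents that add atoms: hydrogen peroxide, OO
Why: MOM-directed ortho-lithiation at C4, borylation and C–B to C–O oxidation (aryllithium hydroxylation) install the third oxygen of the future quinone ring.

**Step 9**
Reactants: 18 2,4-bis(methoxymethoxy)-3-prenylphenol
Product: 19 1,2,4-tris(methoxymethoxy)-3-prenylbenzene
Conditions: NaH (1.2 equiv), MOMCl (1.2 equiv), THF/DMF, 0 °C to rt
Reagents that add atoms: chloromethyl methyl ether, COCCl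
Why: Williamson MOM protection; the free phenol would otherwise direct iodination to the wrong carbon.

**Step 10**
Reactants: 19 1,2,4-tris(methoxymethoxy)-3-prenylbenzene
Product: 20 1-iodo-2,4,5-tris(methoxymethoxy)-3-prenylbenzene
Conditions: NIS (1.05 equiv), MeCN, 0 °C, dark
Reagents that add atoms: N-iodosuccinimide, O=C1CCC(=O)N1I
Why: Electrophilic aromatic iodination goes to the C–H that is ortho and para to two MOM-oxygens (the other free C–H has only one ortho oxygen); the trialkoxyarene is far more nucleophilic than the trisubstituted alkene.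

**Step 11 (key step)**
Reactants: 15 racemic 3-chloro-5-methoxy-7-(methoxymethoxy)-6-prenylchroman-2-one; 20 1-iodo-2,4,5-tris(methoxymethoxy)-3-prenylbenzene
Product: 21 (3R)-5-methoxy-7-(methoxymethoxy)-6-prenyl-3-[2,4,5-tris(methoxymethoxy)-3-prenylphenyl]chroman-2-one
Conditions: NiBr2·diglyme (10 mol %), (4S,4'S)-4,4'-di(heptan-4-yl)-4,4',5,5'-tetrahydro-2,2'-bioxazole (12 mol %), Mn powder (3 equiv), NaI (0.5 equiv), DMA, 5 °C
Reagents that add atoms: none
Why: Proposed new method: stereoconvergent nickel-catalysed reductive cross-coupling in which zerovalent nickel bearing the chiral bioxazoline adds oxidatively to iodide 20, a monovalent nickel species abstracts chlorine from 15 to give the planar C3 lactone α-radical (both enantiomers of 15 converge), and the chiral divalent arylnickel captures this radical to a trivalent nickel that reductively eliminates the C3–C1' bond with 3R fixed by the ligand while Mn turns the cycle over; the closest known reaction type is the nickel/bioxazoline-catalysed enantioconvergent reductive arylation of acyclic α-chloro esters with aryl iodides, extended here to a cyclic aryl lactone.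

**Step 12**
Reactants: 21 (3R)-lactone
Product: 22 (2R)-3-[2-hydroxy-6-methoxy-4-(methoxymethoxy)-5-prenylphenyl]-2-[2,4,5-tris(methoxymethoxy)-3-prenylphenyl]propan-1-ol
Conditions: LiAlH4 (2 equiv), THF, –40 to 0 °C; aq. KNaC4H4O6 work-up
Reagents that add atoms: none
Why: Hydride reduction of the reactive aryl lactone to phenol plus primary alcohol outruns enolisation at low temperature, so the C–H stereocenter is kept.

**Step 13**
Reactants: 22 (2R)-diol
Product: 23 (3R)-5-methoxy-7-(methoxymethoxy)-6-prenyl-3-[2,4,5-tris(methoxymethoxy)-3-prenylphenyl]chroman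
Conditions: PPh3 (1.3 equiv), DIAD (1.3 equiv), THF, 0 °C to rt
Reagents that add atoms: none
Why: Mitsunobu cyclodehydration: the only free phenol displaces the activated primary alcohol (6-exo-tet) to close the chroman; the stereocenter is not a reacting centre, and the ring B oxygens are masked so no dihydrobenzofuran can form.

**Step 14**
Reactants: 23 (3R)-tetra-MOM isoflavan
Product: 25 2-[(3R)-7-hydroxy-5-methoxy-6-prenylchroman-3-yl]-5-hydroxy-6-prenylcyclohexa-2,5-diene-1,4-dione, via hydroxyquinol 24 (not isolated)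
Conditions: 3 M HCl/MeOH (1:4), argon, 45 °C; then NaHCO3 to pH 7, EtOAc, air, rt
Reagents that add atoms: none
Why: Acid-catalysed acetal exchange removes all four MOM groups, and the freed 1,2,4-trihydroxyarene autoxidises in air at neutral pH to the 2-hydroxy-1,4-benzoquinone while the ring A mono-phenol is inert; neutral work-up keeps the C3–H next to the quinone from epimerising.

**Compound list**
1 | resorcinol (benzene-1,3-diol) | Oc1cccc(O)c1 | starting material
2 | 1,3-bis(methoxymethoxy)benzene | COCOc1cccc(OCOC)c1 | intermediate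
3 | prenyl bromide (1-bromo-3-methylbut-2-ene) | CC(C)=CCBr | starting material
4 | 2,6-bis(methoxymethoxy)phenyllithium | [Li]c1c(OCOC)cccc1OCOC | intermediate (not isolated)
5 | 1,3-bis(methoxymethoxy)-2-(3-methylbut-2-en-1-yl)benzene | COCOc1cccc(OCOC)c1CC=C(C)C | intermediate
6 | 2-[3,5-bis(methoxymethoxy)-4-(3-methylbut-2-en-1-yl)phenyl]-4,4,5,5-tetramethyl-1,3,2-dioxaborolane | CC1(C)OB(OC1(C)C)c1cc(OCOC)c(CC=C(C)C)c(OCOC)c1 | intermediate (not isolated)
7 | 3,5-bis(methoxymethoxy)-4-(3-methylbut-2-en-1-yl)phenol | Oc1cc(OCOC)c(CC=C(C)C)c(OCOC)c1 | intermediate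
8 | propiolic acid (prop-2-ynoic acid) | C#CC(=O)O | starting material
9 | 3,5-bis(methoxymethoxy)-4-(3-methylbut-2-en-1-yl)phenyl prop-2-ynoate | C#CC(=O)Oc1cc(OCOC)c(CC=C(C)C)c(OCOC)c1 | intermediate
10 | 5,7-bis(methoxymethoxy)-6-(3-methylbut-2-en-1-yl)-2H-chromen-2-one | O=c1ccc2c(OCOC)c(CC=C(C)C)c(OCOC)cc2o1 | intermediate (not isolated)
11 | 5,7-dihydroxy-6-(3-methylbut-2-en-1-yl)-2H-chromen-2-one | O=c1ccc2c(O)c(CC=C(C)C)c(O)cc2o1 | intermediate
12 | 5-hydroxy-7-(methoxymethoxy)-6-(3-methylbut-2-en-1-yl)-2H-chromen-2-one | O=c1ccc2c(O)c(CC=C(C)C)c(OCOC)cc2o1 | intermediate (not isolated)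
13 | 5-methoxy-7-(methoxymethoxy)-6-(3-methylbut-2-en-1-yl)-2H-chromen-2-one | O=c1ccc2c(OC)c(CC=C(C)C)c(OCOC)cc2o1 | intermediate
14 | lithium enolate of 5-methoxy-7-(methoxymethoxy)-6-(3-methylbut-2-en-1-yl)chroman-2-one (2-lithiooxy-4H-chromene) | [Li]OC1=CCc2c(OC)c(CC=C(C)C)c(OCOC)cc2O1 | intermediate (not isolated)
15 | racemic 3-chloro-5-methoxy-7-(methoxymethoxy)-6-(3-methylbut-2-en-1-yl)chroman-2-one | COc1c(CC=C(C)C)c(OCOC)cc2c1CC(Cl)C(=O)O2 | intermediate
16 | 2,4-bis(methoxymethoxy)-3-(3-methylbut-2-en-1-yl)phenyllithium | [Li]c1ccc(OCOC)c(CC=C(C)C)c1OCOC | intermediate (not isolated)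
17 | dimethyl [2,4-bis(methoxymethoxy)-3-(3-methylbut-2-en-1-yl)phenyl]boronate | COB(OC)c1ccc(OCOC)c(CC=C(C)C)c1OCOC | intermediate (not isolated)
18 | 2,4-bis(methoxymethoxy)-3-(3-methylbut-2-en-1-yl)phenol | Oc1ccc(OCOC)c(CC=C(C)C)c1OCOC | intermediate
19 | 1,2,4-tris(methoxymethoxy)-3-(3-methylbut-2-en-1-yl)benzene | COCOc1ccc(OCOC)c(CC=C(C)C)c1OCOC | intermediate
20 | 1-iodo-2,4,5-tris(methoxymethoxy)-3-(3-methylbut-2-en-1-yl)benzene | COCOc1c(I)cc(OCOC)c(OCOC)c1CC=C(C)C | intermediate
21 | (3R)-5-methoxy-7-(methoxymethoxy)-6-(3-methylbut-2-en-1-yl)-3-[2,4,5-tris(methoxymethoxy)-3-(3-methylbut-2-en-1-yl)phenyl]chroman-2-one | COc1c(CC=C(C)C)c(OCOC)cc2c1C[C@H](c1cc(OCOC)c(OCOC)c(CC=C(C)C)c1OCOC)C(=O)O2 | intermediate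
22 | (2R)-3-[2-hydroxy-6-methoxy-4-(methoxymethoxy)-5-(3-methylbut-2-en-1-yl)phenyl]-2-[2,4,5-tris(methoxymethoxy)-3-(3-methylbut-2-en-1-yl)phenyl]propan-1-ol | Oc1cc(OCOC)c(CC=C(C)C)c(OC)c1C[C@H](c1cc(OCOC)c(OCOC)c(CC=C(C)C)c1OCOC)CO | intermediate
23 | (3R)-5-methoxy-7-(methoxymethoxy)-6-(3-methylbut-2-en-1-yl)-3-[2,4,5-tris(methoxymethoxy)-3-(3-methylbut-2-en-1-yl)phenyl]chroman | COc1c(CC=C(C)C)c(OCOC)cc2c1C[C@H](c1cc(OCOC)c(OCOC)c(CC=C(C)C)c1OCOC)CO2 | intermediate
24 | (3R)-7-hydroxy-5-methoxy-6-(3-methylbut-2-en-1-yl)-3-[2,4,5-trihydroxy-3-(3-methylbut-2-en-1-yl)phenyl]chroman | COc1c(CC=C(C)C)c(O)cc2c1C[C@H](c1cc(O)c(O)c(CC=C(C)C)c1O)CO2 | intermediate (not isolated)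
25 | 2-[(3R)-7-hydroxy-5-methoxy-6-(3-methylbut-2-en-1-yl)chroman-3-yl]-5-hydroxy-6-(3-methylbut-2-en-1-yl)cyclohexa-2,5-diene-1,4-dione (CNP0148998.1) | COc1c(CC=C(C)C)c(O)cc2c1C[C@H](C1=CC(=O)C(O)=C(CC=C(C)C)C1=O)CO2 | target

**Step count and risk**
Total: 14 steps. Longest linear sequence: 11 steps (1, 2, 3, 4, 5, 6, 7, 11, 12, 13, 14); the iodide branch (8, 9, 10) leaves the main line at compound 5.

Step 11 is the most likely to fail. A cyclic α-chloro aryl lactone is outside the proven scope of the coupling; the enantioselectivity may be low, the lactone may be simply dechlorinated, and the product is an epimerisable α-aryl lactone. The fallback sets out from 15 and 20 and comes back at 22. The two are coupled without any attempt at enantiocontrol (NiBr2·diglyme, 4,4'-di-tert-butyl-2,2'-bipyridine, Mn, DMA, rt) to give the racemic 3-aryl lactone F1. The stereocenter is then set in the reduction instead of the coupling, by dynamic kinetic resolution. F1 racemises under KOtBu and is hydrogenated (H2, 10 atm, n-PrOH) with a carbonyl-selective chiral iridium catalyst formed in the flask from [Ir(cod)Cl]2 and a spiro pyridine-aminophosphine ligand. This leaves the prenyl alkenes alone and delivers diol 22 directly.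

Step 7 is the second risk. Hydride attack at C4 is hindered by the peri 5-methoxy group, and the chlorinated aryl lactone loses HCl easily back to 13. The fallback sets out from 13 and comes back at 15. Copper hydride conjugate reduction ([(Ph3P)CuH]6 catalytic, polymethylhydrosiloxane, toluene, rt) gives the isolated saturated lactone F2. This is converted with LiN(SiMe3)2 and Me3SiCl at –78 °C into the trimethylsilyl ketene acetal F3, which is chlorinated with NCS to 15 under non-basic conditions.

Step 14 is the third risk. Four MOM ethers must be cleaved by acid next to two o-prenyl phenol units (possible chroman formation) and an air-sensitive triol. The fallback sets out from 23 and comes back at 25. (NH4)2Ce(NO3)6 (2.5 equiv, MeCN/H2O, 0 °C) cleaves the para-related 2' and 5' MOM ethers oxidatively and gives the bis-MOM quinone F4 without ever freeing the triol. The two remaining MOM groups (one of them a labile vinylogous ester on the quinone) are then removed with dilute HCl in MeOH at room temperature to give 25.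

**Further compounds**
F1 | step 11 | racemic 5-methoxy-7-(methoxymethoxy)-6-(3-methylbut-2-en-1-yl)-3-[2,4,5-tris(methoxymethoxy)-3-(3-methylbut-2-en-1-yl)phenyl]chroman-2-one | COc1c(CC=C(C)C)c(OCOC)cc2c1CC(c1cc(OCOC)c(OCOC)c(CC=C(C)C)c1OCOC)C(=O)O2
F2 | step 7 | 5-methoxy-7-(methoxymethoxy)-6-(3-methylbut-2-en-1-yl)chroman-2-one | COc1c(CC=C(C)C)c(OCOC)cc2c1CCC(=O)O2
F3 | step 7 | 5-methoxy-7-(methoxymethoxy)-6-(3-methylbut-2-en-1-yl)-2-(trimethylsilyloxy)-4H-chromene | COc1c(CC=C(C)C)c(OCOC)cc2c1CC=C(O[Si](C)(C)C)O2
F4 | step 14 | 2-[(3R)-5-methoxy-7-(methoxymethoxy)-6-(3-methylbut-2-en-1-yl)chroman-3-yl]-5-(methoxymethoxy)-6-(3-methylbut-2-en-1-yl)cyclohexa-2,5-diene-1,4-dione | COc1c(CC=C(C)C)c(OCOC)cc2c1C[C@H](C1=CC(=O)C(OCOC)=C(CC=C(C)C)C1=O)CO2
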